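**Retrosynthetic overview**
1. Ring labels: A is the resorcinol-type benzene ring, C is the heterocycle O1–C2–C3–C4–C4a–C8a, B is the aryl ring on C3, and D is the dimethylpyran fused to B. C3 is an epimerisable α-aryl ketone centre, so it is set late. The achiral isoflavone is reduced by asymmetric transfer hydrogenation with dynamic kinetic resolution, C4 is re-oxidised, and the silyl group is removed.
2. Key disconnection: C3 is excised from ring C together with rings B and D (cuts at C2–C3 and C3–C4). What remains, O1–C2–C4–C4a–C8a, is the five-membered ring of 6-hydroxybenzofuran-3(2H)-one. The excised unit is an aryl(chloro)carbene made from a chlorodiazirine.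
3. Enabling feature: in ring C, C3 lies between C2, which bears O1, and C4, which bears the carbonyl oxygen. Without C3 these two oxygen-bearing carbons are neighbours, so the silylated benzofuranone offers a C=C bond with an oxygen donor on each carbon. That bond captures the carbene, and the same two oxygens stabilise the chromenylium ion formed when the strained chlorocyclopropane opens.
4. Order of rings: A, B and D are bought with the two starting materials. The five-membered O-heterocycle is also bought and is enlarged to six-membered ring C in the key step, by way of a transient three-membered ring.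

Key step: step 6

Remark: CIP analysis of the given structure (C4 > C2 > C1' of ring B > H) gives the 3S configuration. The (S,S)-configured reduction catalyst is chosen on that basis.

**Step 1**
Reactants: 1 6-hydroxybenzofuran-3(2H)-one
Product: 2 3,6-bis(triisopropylsilyloxy)benzofuran
Conditions: TIPSOTf (2.3 equiv), Et3N (3 equiv), CH2Cl2, 0 °C to rt
Reagents that add atoms: triisopropylsilyl triflate, CC(C)[Si](OS(=O)(=O)C(F)(F)F)(C(C)C)C(C)C
Why: Soft enolisation and silylation with a silyl triflate and an amine should silylate the phenol and turn the ketone into the aromatic 3-silyloxybenzofuran in one operation, which installs both the later C7–O protecting group and the activating enol ether.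

**Step 2**
Reactants: 3 7-methoxy-2,2-dimethyl-2H-chromene
Product: 5 7-methoxy-2,2-dimethyl-2H-chromene-6-carbaldehyde, via aryl iminium salt 4 (not isolated)
Conditions: POCl3, DMF, 0 to 50 °C; then ice-water
Reagents that add atoms: N,N-dimethylformamide, CN(C)C=O; water, O
Why: In this Vilsmeier–Haack formylation the chloroiminium ion should attack C6, which is para to the pyran oxygen, ortho to the methoxy group and less crowded than C8, while the ring D double bond is shielded by the adjacent gem-dimethyl carbon and water hydrolyses 4 to the aldehyde.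

**Step 3**
Reactants: 5 7-methoxy-2,2-dimethyl-2H-chromene-6-carbaldehyde
Product: 8 7-methoxy-2,2-dimethyl-2H-chromene-6-carbonitrile, via aldoxime 6 (not isolated), via oxime acetate 7 (not isolated)
Conditions: NH2OH·HCl, pyridine, rt; then Ac2O, 90 °C
Reagents that add atoms: hydroxylamine hydrochloride, Cl.NO
Why: Oxime formation, O-acetylation and pyridine-induced loss of acetic acid (aldoxime dehydration) should give the nitrile under non-acidic conditions that leave the chromene untouched.

**Step 4**
Reactants: 8 7-methoxy-2,2-dimethyl-2H-chromene-6-carbonitrile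
Product: 10 7-methoxy-2,2-dimethyl-2H-chromene-6-carboximidamide hydrochloride, via lithium bis(silyl)amidinate 9 (not isolated)
Conditions: LiN(SiMe3)2, THF, 0 °C to rt; then HCl (4 M in dioxane), 0 °C
Reagents that add atoms: lithium bis(trimethylsilyl)amide, [Li]N([Si](C)(C)C)[Si](C)(C)C; hydrogen chloride, Cl
Why: Addition of the silylamide to the nitrile (amidine synthesis, helped by lithium chelation to the ortho-methoxy group) should give 9, and anhydrous HCl then strips both silyl groups so that the amidinium chloride precipitates before acid can add to the chromene.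

**Step 5**
Reactants: 10 7-methoxy-2,2-dimethyl-2H-chromene-6-carboximidamide hydrochloride
Product: 11 3-chloro-3-(7-methoxy-2,2-dimethyl-2H-chromen-6-yl)-3H-diazirine
Conditions: aq NaOCl, NaCl, DMSO/pentane, 0 °C; kept as a cold, dilute pentane/toluene solution
Reagents that add atoms: sodium hypochlorite, [Na+].[O-]Cl
Why: In this Graham oxidation, N-chlorination of the amidine, base-induced N–N ring closure and chloride transfer to carbon should give the aryl chlorodiazirine, which passes at once into pentane away from the oxidant, and uncatalysed alkaline hypochlorite is slow towards the hindered ring D alkene.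

**Step 6**
Reactants: 11 3-chloro-3-(7-methoxy-2,2-dimethyl-2H-chromen-6-yl)-3H-diazirine; 2 3,6-bis(triisopropylsilyloxy)benzofuran
Product: 15 3-(7-methoxy-2,2-dimethyl-2H-chromen-6-yl)-7-(triisopropylsilyloxy)-4H-chromen-4-one, via aryl(chloro)carbene 12 (not isolated), via chlorocyclopropane 13 (not isolated), via silyloxychromenylium chloride 14 (not isolated)
Conditions: 2 (2 equiv), Na2CO3, MeCN/toluene, 45 °C, slow addition of 11
Reagents that add atoms: none
Why: Proposed new method: thermal loss of N2 from 11 gives the singlet, electrophilic carbene 12, which adds to the C2=C3 bond of 2, the most nucleophilic π bond present because C2 carries O1 and C3 carries the silyloxy group, to give 13. The chloride on the apex carbon then leaves with disrotatory 2π-electrocyclic opening of the bond shared by the two rings (Woodward–Hoffmann–DePuy mode for the endo chloride, prior ionisation to an aryl-stabilised cyclopropyl cation for the exo chloride), so release of cyclopropane strain turns the five-membered ring into the six-membered ring of 14. Chloride removes the silyl group only from the cationic oxygen on C4, which gives the C4 carbonyl of 15 while the neutral aryl silyl ether on C7 stays. The closest known reaction types are the Ciamician–Dennstedt-type carbon insertion of aryl chlorodiazirines into pyrroles, indoles and indenes, the dihalocarbene ring enlargement of benzofuran, and the dihalocarbene ring enlargement of cyclic silyl enol ethers to 2-haloenones, whereas the pairing of an aryl(chloro)carbene with a 3-silyloxybenzofuran is not described. The only ring that is closed is the transient three-membered ring ([2+1] cheletropic addition), ring C results from cleavage of the shared bond, and the three stereocentres of 13 are erased in planar 14, so no stereocontrol is needed at this stage. The step needs chemoselectivity against the ring D double bond, the ortho-methoxy C–H bonds and unreacted 11 (azine formation), and this should be secured by the excess of the doubly oxygen-activated 2, by slow addition of 11 and by the gem-dimethyl shielding of the ring D alkene.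

**Step 7**
Reactants: 15 3-(7-methoxy-2,2-dimethyl-2H-chromen-6-yl)-7-(triisopropylsilyloxy)-4H-chromen-4-one
Product: 17 (3S,4S)-3-(7-methoxy-2,2-dimethyl-2H-chromen-6-yl)-7-(triisopropylsilyloxy)chroman-4-ol, via racemising isoflavanone 16 (not isolated)
Conditions: RuCl[(S,S)-TsDPEN](p-cymene) (3 mol %), HCO2H/Et3N (5:2), EtOAc, 40 °C
Reagents that add atoms: none
Why: In this Noyori–Ikariya asymmetric transfer hydrogenation run as a cascade, the ruthenium hydride should first add to C2 (conjugate reduction) to give 16, which racemises through its enol in the presence of Et3N, and the (S,S)-catalyst should then reduce the 3S enantiomer faster, anti to the C3 aryl group and from the face that gives 4S (dynamic kinetic resolution, CH/π contact of the p-cymene ligand with ring A), so that C3 and C4 are set together as the cis alcohol and the unpolarised ring D alkene is left alone.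

**Step 8**
Reactants: 17 (3S,4S)-3-(7-methoxy-2,2-dimethyl-2H-chromen-6-yl)-7-(triisopropylsilyloxy)chroman-4-ol
Product: 18 (3S)-3-(7-methoxy-2,2-dimethyl-2H-chromen-6-yl)-7-(triisopropylsilyloxy)chroman-4-one
Conditions: Dess–Martin periodinane, NaHCO3, CH2Cl2, 0 °C
Reagents that add atoms: none
Why: The Dess–Martin oxidation runs under buffered, near-neutral conditions at low temperature, so the C4 carbinol should be oxidised without enolisation of the new α-aryl ketone, C3 keeps its 3S configuration, and the silyl ether and the chromene are inert.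

**Step 9**
Reactants: 18 (3S)-3-(7-methoxy-2,2-dimethyl-2H-chromen-6-yl)-7-(triisopropylsilyloxy)chroman-4-one
Product: 19 (3S)-7-hydroxy-3-(7-methoxy-2,2-dimethyl-2H-chromen-6-yl)chroman-4-one
Conditions: Et3N·3HF, THF, 0 °C; pH 6 buffer work-up
Reagents that add atoms: none
Why: Fluoride cleavage of the aryl silyl ether, which is activated by the para carbonyl group, with the slightly acidic Et3N·3HF should free the C7 phenol without producing basic fluoride or phenoxide that could enolise C3, so the 3S centre is kept.

**Compound list**
1 | 6-hydroxybenzofuran-3(2H)-one | O=C1COc2cc(O)ccc12 | starting material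
2 | 3,6-bis(triisopropylsilyloxy)benzofuran | CC(C)[Si](Oc1ccc2c(O[Si](C(C)C)(C(C)C)C(C)C)coc2c1)(C(C)C)C(C)C | intermediate
3 | 7-methoxy-2,2-dimethyl-2H-chromene | COc1ccc2C=CC(C)(C)Oc2c1 | starting material
4 | N,N-dimethyl-(7-methoxy-2,2-dimethyl-2H-chromen-6-yl)methaniminium dichlorophosphate | C[N+](C)=Cc1cc2C=CC(C)(C)Oc2cc1OC.[O-]P(=O)(Cl)Cl | intermediate
5 | 7-methoxy-2,2-dimethyl-2H-chromene-6-carbaldehyde | O=Cc1cc2C=CC(C)(C)Oc2cc1OC | intermediate
6 | (E)-7-methoxy-2,2-dimethyl-2H-chromene-6-carbaldehyde oxime | O/N=C/c1cc2C=CC(C)(C)Oc2cc1OC | intermediate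
7 | (E)-7-methoxy-2,2-dimethyl-2H-chromene-6-carbaldehyde O-acetyl oxime | CC(=O)O/N=C/c1cc2C=CC(C)(C)Oc2cc1OC | intermediate
8 | 7-methoxy-2,2-dimethyl-2H-chromene-6-carbonitrile | N#Cc1cc2C=CC(C)(C)Oc2cc1OC | intermediate
9 | lithium N,N'-bis(trimethylsilyl)-7-methoxy-2,2-dimethyl-2H-chromene-6-carboximidamidate | [Li]N([Si](C)(C)C)C(=N[Si](C)(C)C)c1cc2C=CC(C)(C)Oc2cc1OC | intermediate
10 | 7-methoxy-2,2-dimethyl-2H-chromene-6-carboximidamide hydrochloride | Cl.NC(=N)c1cc2C=CC(C)(C)Oc2cc1OC | intermediate
11 | 3-chloro-3-(7-methoxy-2,2-dimethyl-2H-chromen-6-yl)-3H-diazirine | ClC1(N=N1)c1cc2C=CC(C)(C)Oc2cc1OC | intermediate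
12 | chloro(7-methoxy-2,2-dimethyl-2H-chromen-6-yl)carbene | Cl[C]c1cc2C=CC(C)(C)Oc2cc1OC | intermediate
13 | 1-chloro-1-(7-methoxy-2,2-dimethyl-2H-chromen-6-yl)-4,6b-bis(triisopropylsilyloxy)-1a,6b-dihydro-1H-cyclopropa[b]benzofuran (racemic, both C1 epimers) | ClC1(c2cc3C=CC(C)(C)Oc3cc2OC)C2Oc3cc(O[Si](C(C)C)(C(C)C)C(C)C)ccc3C12O[Si](C(C)C)(C(C)C)C(C)C | intermediate
14 | 3-(7-methoxy-2,2-dimethyl-2H-chromen-6-yl)-4,7-bis(triisopropylsilyloxy)chromenylium chloride | [Cl-].COc1cc2OC(C)(C)C=Cc2cc1-c1c[o+]c2cc(O[Si](C(C)C)(C(C)C)C(C)C)ccc2c1O[Si](C(C)C)(C(C)C)C(C)C | intermediate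
15 | 3-(7-methoxy-2,2-dimethyl-2H-chromen-6-yl)-7-(triisopropylsilyloxy)-4H-chromen-4-one | COc1cc2OC(C)(C)C=Cc2cc1C1=COc2cc(O[Si](C(C)C)(C(C)C)C(C)C)ccc2C1=O | intermediate
16 | rac-3-(7-methoxy-2,2-dimethyl-2H-chromen-6-yl)-7-(triisopropylsilyloxy)chroman-4-one (racemising) | COc1cc2OC(C)(C)C=Cc2cc1C1COc2cc(O[Si](C(C)C)(C(C)C)C(C)C)ccc2C1=O | intermediate
17 | (3S,4S)-3-(7-methoxy-2,2-dimethyl-2H-chromen-6-yl)-7-(triisopropylsilyloxy)chroman-4-ol (cis) | COc1cc2c(cc1[C@H]1COc3cc(O[Si](C(C)C)(C(C)C)C(C)C)ccc3[C@H]1O)C=CC(C)(C)O2 | intermediate
18 | (3S)-3-(7-methoxy-2,2-dimethyl-2H-chromen-6-yl)-7-(triisopropylsilyloxy)chroman-4-one | COc1cc2c(cc1[C@H]1COc3cc(O[Si](C(C)C)(C(C)C)C(C)C)ccc3C1=O)C=CC(C)(C)O2 | intermediate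
19 | (3S)-7-hydroxy-3-(7-methoxy-2,2-dimethyl-2H-chromen-6-yl)chroman-4-one | COc1cc2c(cc1[C@H]1COc3cc(O)ccc3C1=O)C=CC(C)(C)O2 | target

**Totals**
Total step count: 9. Longest linear sequence: 8 steps (3 to 19, steps 2 to 9). Step 1 is a one-step side branch.

**Steps most likely to fail**

**Step 6 (Proposed new method).**
- What may go wrong: the electron-rich carbene may be used up before it reaches C2=C3 of 2, through azine formation with unreacted diazirine, insertion into the ortho-methoxy C–H bonds, or addition to the ring D double bond. The exo-chloro epimer of the cyclopropane may also be slow to ionise.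
- Fallback (known chemistry): it sets out from 2 and comes back at 15. Ring C still comes from the five-membered ring.
- Dibromocarbene (CHBr3, KOtBu, pentane, −20 °C) is added to the same C2=C3 bond to give the dibromocyclopropane adduct F1. On warming, F1 opens with loss of the silyl bromide to 3-bromo-7-(triisopropylsilyloxy)-4H-chromen-4-one F2. This is the established dihalocarbene ring enlargement of cyclic silyl enol ethers.
- Rings B and D are then attached by cross-coupling. Commercial 4-bromo-3-methoxyphenol and 3-methylbut-2-enal (PhB(OH)2, AcOH, toluene, reflux) give 6-bromo-7-methoxy-2,2-dimethyl-2H-chromene F3.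
- Miyaura borylation (B2pin2, PdCl2(dppf), KOAc, dioxane, 80 °C) gives the pinacol boronate F4. Suzuki–Miyaura coupling of F2 with F4 (Pd(PPh3)4, K3PO4, dioxane/H2O, 70 °C) gives 15.

**Step 5.**
- What may go wrong: hypochlorite may chlorinate the ring D double bond or the electron-rich C8 position. The donor-substituted diazirine may also lose nitrogen or ionise at its C–Cl bond during extraction and storage.
- Fallback: it sets out from 5 and comes back at 15 by way of carbene 12, so steps 3 to 5 drop out.
- The aldehyde is converted with SOCl2 and catalytic DMF (CH2Cl2, 0 °C) into 6-(dichloromethyl)-7-methoxy-2,2-dimethyl-2H-chromene F5, which is used crude.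
- Base-induced α-elimination (KOtBu, pentane/THF, −40 °C) in the presence of 2 generates 12, or its carbenoid, directly in the flask. It then follows the path of step 6.
- This replaces oxidative N–N bond formation and nitrogen extrusion by the classical benzal halide route to aryl halocarbenes.

**Step 7.**
- What may go wrong: conjugate reduction of the vinylogous ester may stall. Racemisation of the intermediate ketone may be too slow relative to its reduction because of the ortho-methoxy aryl group, which would erode facial and diastereoselectivity. The electron-rich C4 carbinol may ionise in formic acid and dehydrate.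
- Fallback: it sets out from 15 and comes back at 18, replacing steps 7 and 8.
- 1,4-Reduction with LiBH(s-Bu)3 (THF, −78 °C) gives the lithium enolate F6, which is trapped with allyl chloroformate as the allyl enol carbonate F7.
- Decarboxylative asymmetric protonation catalysed by zerovalent palladium (Pd2(dba)3, t-BuPHOX ligand, Meldrum's acid, dioxane, 40 °C), a reaction type established for isoflavanones, sets C3 directly at the ketone level.
- The ligand antipode that delivers 3S is fixed in a pilot run.

**Further compounds**
F1 | step 6 | 1,1-dibromo-4,6b-bis(triisopropylsilyloxy)-1a,6b-dihydro-1H-cyclopropa[b]benzofuran (racemic) | BrC1(Br)C2Oc3cc(O[Si](C(C)C)(C(C)C)C(C)C)ccc3C12O[Si](C(C)C)(C(C)C)C(C)C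
F2 | step 6 | 3-bromo-7-(triisopropylsilyloxy)-4H-chromen-4-one | O=C1C(Br)=COc2cc(O[Si](C(C)C)(C(C)C)C(C)C)ccc12
F3 | step 6 | 6-bromo-7-methoxy-2,2-dimethyl-2H-chromene | COc1cc2OC(C)(C)C=Cc2cc1Br
F4 | step 6 | 2-(7-methoxy-2,2-dimethyl-2H-chromen-6-yl)-4,4,5,5-tetramethyl-1,3,2-dioxaborolane | COc1cc2OC(C)(C)C=Cc2cc1B1OC(C)(C)C(C)(C)O1
F5 | step 5 | 6-(dichloromethyl)-7-methoxy-2,2-dimethyl-2H-chromene | ClC(Cl)c1cc2C=CC(C)(C)Oc2cc1OC
F6 | step 7 | lithium 3-(7-methoxy-2,2-dimethyl-2H-chromen-6-yl)-7-(triisopropylsilyloxy)-2H-chromen-4-olate | [Li]OC1=C(COc2cc(O[Si](C(C)C)(C(C)C)C(C)C)ccc12)c1cc2C=CC(C)(C)Oc2cc1OC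
F7 | step 7 | allyl 3-(7-methoxy-2,2-dimethyl-2H-chromen-6-yl)-7-(triisopropylsilyloxy)-2H-chromen-4-yl carbonate | C=CCOC(=O)OC1=C(COc2cc(O[Si](C(C)C)(C(C)C)C(C)C)ccc12)c1cc2C=CC(C)(C)Oc2cc1OC
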